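**Assumption:** The SMILES is read as the 29-membered lactone with one carbonyl carbon (C1), 27 CH2 groups (C2–C28) and one ring oxygen, without stereocentres. Hexadecan-16-olide and dodec-11-en-1-ol are taken as catalogue compounds.

## Analysis of the target

Octacosan-28-olide 7 is a single 29-membered ring made of the ester unit C1(=O)–O and an unbroken run of 27 methylene groups, C2 to C28 (C1 is the lactone carbonyl carbon, C28 the carbon on the ring oxygen). There is no stereocentre, no double bond and no branch, so the whole problem is one of connectivity and ring closure. The only sensitive group is the lactone, which rules out hydride reagents, hot aqueous base and hard carbon nucleophiles late in the route. The difficulty lies in three things: no 28-carbon α,ω-difunctional chain can be bought; closure of a strain-free 29-membered ring must compete with intermolecular reaction; and the C2–C28 run offers no handle, so a C–C bond formed inside it must leave no trace. A practical point adds to this: homologues (C27, C29) and open-chain esters of the same polarity would be nearly inseparable from a waxy lactone, so steps that can shift chain length should be avoided. The feature that invites the chosen strategy is this handle-free methylene run of the 29-membered ring. Its bond C16–C17 divides the carbons into a C16 and a C12 block that can both be bought, and the ester O–C1 already present in the target can act as the tether that makes an sp3–sp3 coupling across C16–C17 intramolecular.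

## Retrosynthetic reasoning

**Cut C16–C17 (7 ⇒ 6).** The ring of 7 is opened not at the ester but at an sp3–sp3 bond in the middle of the methylene run. This gives 12-(9-borabicyclo[3.3.1]nonan-9-yl)dodecyl 16-iodohexadecanoate 6, with a primary iodide at C16 and a primary borane at C17. All CH2–CH2 bonds are chemically alike, so the cut is placed where supply and stability are best. The C16 and C12 halves are commercial; the halide is far from C1, so no α- or β-halo ester chemistry arises; and the boron is far from O28, so no β-alkoxyborane elimination can occur. The gain is that completion of the C28 chain and ring closure become one operation. The target's own ester is the tether, so no protecting group is needed, and the product is saturated, so no hydrogenation follows. The forward reaction must join two primary alkyl carbons that carry β-hydrogens, at room temperature, beside an ester, and under dilution.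

**Cut C17–B (6 ⇒ 5).** The borane at C17 of 6 is traced back to the terminal alkene of dodec-11-en-1-yl 16-iodohexadecanoate 5 by anti-Markovnikov hydroboration in the same flask. The alkene is a masked nucleophile that stays silent during ester formation.

**Cut the acyl C1–O bond (5 ⇒ 3 + 4).** The ester is made between 16-iodohexadecanoic acid 3 and dodec-11-en-1-ol 4 at preparative concentration, where ester formation has no entropic cost. This reverses the textbook logic: the ester is formed intermolecularly and the ring is closed by a C–C bond.

**Cut C16–I back to the O–C16 bond (3 ⇒ 2 ⇒ 1).** The ω-iodo acid 3 comes from the bulk musk hexadecan-16-olide 1 by alkyl–oxygen cleavage with a silyl iodide, through trimethylsilyl 16-iodohexadecanoate 2. Lactone 1 supplies C1–C16 with both ends already differentiated, acid at C1 and leaving group at C16, without any protecting group.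

## Alternatives that were turned down

**Alternative 1:** The textbook disconnection cuts the acyl C1–O bond of the target. The precursor is 28-hydroxyoctacosanoic acid A1, closed by Yamaguchi macrolactonization at high dilution. The ring closure itself is dependable. It was turned down because A1 cannot be bought: its chain must be built by an sp3–sp3 coupling of a C16 and a C12 piece anyway, with hydroxyl and carboxyl masked during the coupling and freed afterwards. Chain assembly and ring closure are then paid for separately, in five or more steps.

**Alternative 2:** Ring-closing metathesis followed by hydrogenation. The diene ester dodec-11-en-1-yl octadec-17-enoate A2 would be closed with a second-generation Grubbs catalyst at high dilution to the E/Z mixture of oxacyclononacos-18-en-2-one A3, and A3 would then be reduced with H2 over Pd/C. It was turned down for three reasons: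
- The C18 acyl half of A2, with its terminal alkene, is not purchasable and costs extra steps.
- Ruthenium hydrides from catalyst decay can move a terminal double bond of A2 before closure; the ring-contracted C27 and C26 homologues of A3 that result would be hard to separate from the target after hydrogenation.
- The alkene of A3 is a trace that needs its own removal step.

A three-component variant, ring-expanding insertion of a C8 cycloalkene into undec-10-en-1-yl undec-10-enoate A4, was also considered. Nothing in the two unbiased terminal olefins of A4 limits insertion to one cycloalkene unit, so C20, C28 and C36 lactones would be expected side by side.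

**Alternative 3:** A symmetry-based electrochemical route. Kolbe anodic dimerization of 15-methoxy-15-oxopentadecanoic acid A5 would give dimethyl octacosanedioate A6. Acyloin ring closure of A6 and deoxygenation would give cyclooctacosanone A7, and Baeyer–Villiger oxidation would insert the ring oxygen. The symmetry of A7 removes every regiochemical question. It was turned down on step economy: preparation of the half-ester A5, electrolysis to A6, acyloin closure with sodium and Me3SiCl, deoxygenation and a slow peracid oxidation of a strain-free large-ring ketone add up to about six steps. Chain, ring and oxygen are each installed in a separate operation, and unreacted A7 would be hard to separate from the target.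

Key step: step 3

## Route

Step 1
Reactants: 1 hexadecan-16-olide
Product: 3 16-iodohexadecanoic acid, via trimethylsilyl 16-iodohexadecanoate 2 (not isolated)
Conditions: NaI, Me3SiCl, MeCN, reflux; then H2O
Reagents that add atoms: sodium iodide, [Na+].[I-] (the iodine of 3); chlorotrimethylsilane, C[Si](C)(C)Cl (its Me3Si group stands in intermediate 2 only)
Why: Ester cleavage by iodotrimethylsilane made in the flask: silylation of the lactone carbonyl oxygen turns C16 into an alkyl electrophile, iodide opens the O–C16 bond by SN2 at this primary carbon to give 2, and water frees the acid; this is the known opening of lactones to ω-iodo acids, and no stereocentre is involved.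

Step 2
Reactants: 3 16-iodohexadecanoic acid; 4 dodec-11-en-1-ol
Product: 5 dodec-11-en-1-yl 16-iodohexadecanoate
Conditions: DCC, DMAP (cat.), CH2Cl2, 0 °C to rt
Reagents that add atoms: none
Why: Steglich esterification: DCC turns 3 into an O-acylisourea and DMAP relays the acyl group to the primary alcohol 4 at preparative concentration; the primary iodide and the terminal alkene are inert at room temperature and no stereocentre is formed.

Step 3
Reactants: 5 dodec-11-en-1-yl 16-iodohexadecanoate
Product: 7 octacosan-28-olide, via alkylborane 6 (not isolated)
Conditions: 9-BBN-H (1.1 equiv), THF, 0 °C to rt; then slow addition (16 h) to Pd(OAc)2 (10 mol%), PCy3 (20 mol%), K3PO4·H2O (3 equiv), THF, rt, final 2 mM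
Reagents that add atoms: 9-borabicyclo[3.3.1]nonane (9-BBN-H), B1C2CCCC1CCC2 (its boron and ring stand in intermediate 6 only; 7 keeps only its hydrogen)
Why: Proposed new method: a B-alkyl Suzuki–Miyaura coupling of two unactivated primary sp3 carbons run as a macrocyclization; the closest known reaction types are the intermolecular palladium/trialkylphosphine coupling of B-alkyl-9-BBN reagents with primary alkyl iodides and bromides that carry β-hydrogens (ester-tolerant, room temperature) and the B-alkyl Suzuki–Miyaura macrocyclization onto alkenyl iodides. Mechanism: 9-BBN-H adds anti-Markovnikov to the terminal alkene of 5, leaving ester and C–I untouched, to give 6; zerovalent palladium bis(tricyclohexylphosphine), formed in the flask from Pd(OAc)2 and PCy3, enters the primary C16–I bond by SN2-type oxidative addition; hydroxide from K3PO4·H2O turns the boron at C17 into a borate whose primary alkyl group passes to divalent palladium; reductive elimination forms C16–C17. The ring closure is an end-to-end macrocyclization without Baldwin constraints, in which a 30-membered dialkylpalladium chelate collapses to the strain-free 29-membered lactone, and no stereocentre is created. The first selectivity needed is ring against oligomer: the iodide is used instead of the bromide because oxidative addition is bimolecular in catalyst and substrate and must stay fast at millimolar concentration, so that under syringe-pump addition free 6 should not build up and each alkylpalladium iodide should meet its own tethered borate (effective molarity for large strain-free rings is expected in the 10^-2 M range) before a foreign one. The second is coupling against β-hydride elimination: alkylpalladium halides that carry two bulky trialkylphosphines have no free cis site and persist at room temperature, so the intermediate can wait for the slow intramolecular transmetalation. The third is chemoselectivity: only the primary C17–B bond should transmetalate, the two secondary B–C bonds of the bicycle being hindered, and the mild hydrated phosphate base in THF should leave the ester intact.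

## Compound list

1 | hexadecan-16-olide (oxacycloheptadecan-2-one) | O=C1CCCCCCCCCCCCCCCO1 | starting material
2 | trimethylsilyl 16-iodohexadecanoate | C[Si](C)(C)OC(=O)CCCCCCCCCCCCCCCI | intermediate (not isolated)
3 | 16-iodohexadecanoic acid | OC(=O)CCCCCCCCCCCCCCCI | intermediate
4 | dodec-11-en-1-ol | OCCCCCCCCCCC=C | starting material
5 | dodec-11-en-1-yl 16-iodohexadecanoate | ICCCCCCCCCCCCCCCC(=O)OCCCCCCCCCCC=C | intermediate
6 | 12-(9-borabicyclo[3.3.1]nonan-9-yl)dodecyl 16-iodohexadecanoate | ICCCCCCCCCCCCCCCC(=O)OCCCCCCCCCCCCB1C2CCCC1CCC2 | intermediate (not isolated)
7 | octacosan-28-olide (oxacyclononacosan-2-one) | O=C1CCCCCCCCCCCCCCCCCCCCCCCCCCCO1 | target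

## Step count and risks

Total step count: 3. Longest linear sequence: 3 steps (1 → 3 → 5 → 7).

**Step 3 (key step, proposed new method).** Three processes are most likely to go wrong:
- Catalyst turnover may fall behind the addition rate, so that free 6 accumulates and intermolecular transmetalation to chain and ring oligomers takes over.
- β-Hydride elimination or hydrodehalogenation of the alkylpalladium iodide may occur during the long wait for the tethered borate.
- The catalyst may decay at sub-millimolar palladium concentration, through phosphine oxidation or quaternization of PCy3 by the primary iodide.

Fallback, by known chemistry, setting out from 3 and 4 and coming back at 7: the same C16–C17 bond is made intermolecularly at ordinary concentration and the ring is then closed at the ester. Alcohol 4 would be acetylated (Ac2O, pyridine) to dodec-11-en-1-yl acetate F1, and acid 3 esterified (MeOH, cat. H2SO4) to methyl 16-iodohexadecanoate F2. Hydroboration of F1 with 9-BBN-H in THF would give 12-(9-borabicyclo[3.3.1]nonan-9-yl)dodecyl acetate F3, which would be coupled in the same flask with F2 (Pd(OAc)2, PCy3, K3PO4·H2O, THF, rt, about 0.3 M) to methyl 28-acetoxyoctacosanoate F4. Saponification of both esters of F4 (KOH, EtOH/H2O, reflux; then HCl) would give 28-hydroxyoctacosanoic acid F5. Yamaguchi macrolactonization of F5 (2,4,6-trichlorobenzoyl chloride, Et3N, THF; then slow addition to DMAP in toluene at reflux) would close the ring to 7.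

**Step 1.** The most likely failure is incomplete O–C16 cleavage, because SN2 attack of iodide on an unactivated primary carbon of a strain-free ester is slow; acid-promoted ring-opening oligomerization of 1 to polyester may accompany it. Fallback, setting out from 1 and coming back at 3: Brønsted-acid opening with HBr (33% in AcOH) and a trace of H2SO4 at 80 °C would give 16-bromohexadecanoic acid F6, which can be crystallised, and halide exchange of F6 with NaI in acetone at reflux would give 3.

**Step 2.** The most likely failures are rearrangement of the O-acylisourea to the unreactive N-acylurea and slow N-alkylation of DMAP by the primary iodide, both of which lower conversion, and difficult separation of the waxy ester from the urea. Fallback, setting out from 3 and 4 and coming back at 5: Mitsunobu esterification (PPh3, DIAD, THF, 0 °C to rt) activates the alcohol instead of the acid and forms the C28–O bond by SN2 attack of the carboxylate of 3 on the alkoxyphosphonium ion of 4. This fallback makes no new compound, hence the entry F0.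

## Further compounds

F1 | step 3 | dodec-11-en-1-yl acetate | CC(=O)OCCCCCCCCCCC=C
F2 | step 3 | methyl 16-iodohexadecanoate | COC(=O)CCCCCCCCCCCCCCCI
F3 | step 3 | 12-(9-borabicyclo[3.3.1]nonan-9-yl)dodecyl acetate | CC(=O)OCCCCCCCCCCCCB1C2CCCC1CCC2
F4 | step 3 | methyl 28-acetoxyoctacosanoate | COC(=O)CCCCCCCCCCCCCCCCCCCCCCCCCCCOC(C)=O
F5 | step 3 | 28-hydroxyoctacosanoic acid | OCCCCCCCCCCCCCCCCCCCCCCCCCCCC(=O)O
F6 | step 1 | 16-bromohexadecanoic acid | OC(=O)CCCCCCCCCCCCCCCBr
F0 | step 2 | none | none
A1 | alternative 1 | 28-hydroxyoctacosanoic acid | OCCCCCCCCCCCCCCCCCCCCCCCCCCCC(=O)O
A2 | alternative 2 | dodec-11-en-1-yl octadec-17-enoate | C=CCCCCCCCCCCCCCCCC(=O)OCCCCCCCCCCC=C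
A3 | alternative 2 | oxacyclononacos-18-en-2-one (E/Z mixture) | O=C1CCCCCCCCCCCCCCCC=CCCCCCCCCCCO1
A4 | alternative 2 | undec-10-en-1-yl undec-10-enoate | C=CCCCCCCCCC(=O)OCCCCCCCCCC=C
A5 | alternative 3 | 15-methoxy-15-oxopentadecanoic acid | COC(=O)CCCCCCCCCCCCCC(=O)O
A6 | alternative 3 | dimethyl octacosanedioate | COC(=O)CCCCCCCCCCCCCCCCCCCCCCCCCCC(=O)OC
A7 | alternative 3 | cyclooctacosanone | O=C1CCCCCCCCCCCCCCCCCCCCCCCCCCC1
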